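## Retrosynthetic overview

1. Caraganin C comes from its bis-silyl ether. The chroman ring is closed last (C2–O1) by acid etherification of a 2,4-dimethoxybenzylic alcohol, made by opening a trans-3,4-disubstituted 7-methoxydihydrocoumarin with 2,4-dimethoxyphenyllithium and reducing in the same pot.
2. The C3–benzyl bond comes from trans-selective enolate benzylation of the 4-alkenyl dihydrocoumarin.
3. The key C4–alkenyl bond joins two electrophilic carbons reductively: 7-methoxycoumarin, used as a chiral nickel homoenolate (C4 made nucleophilic), and an (E)-alkenyl bromide. This sets C4, which then controls C3 and C2.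
4. Building blocks: p-coumaric acid (alkenyl bromide), p-cresol (benzyl bromide), 1-bromo-2,4-dimethoxybenzene.
5. Ring order: ring A and the pyranone ring are bought together as the coumarin; the oxygen ring is opened once and re-closed as the chroman. No aryl ring is built.

Assumption: which enantiomer of the PyBox ligand gives the (4S)-lactone 10 cannot be predicted with certainty; whichever proves to furnish it is the one used.

## Route

Step 1
Reactants: 1 (E)-3-(4-hydroxyphenyl)prop-2-enoic acid (p-coumaric acid)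
Product: 3 (E)-3-[4-(tert-butyldimethylsilyloxy)phenyl]prop-2-enoic acid, via bis-silylated silyl ester 2 (not isolated)
Conditions: TBSCl (2.3 equiv), imidazole (4 equiv), DMF, rt; then THF/H2O/AcOH (cat.), rt, 1 h
Reagents that add atoms: tert-butyldimethylsilyl chloride (TBSCl), CC(C)(C)[Si](C)(C)Cl
Why: Silylation of phenol and acid, then selective hydrolysis of the much more labile silyl ester, leaves only the aryl silyl ether.

Step 2
Reactants: 3 (E)-3-[4-(tert-butyldimethylsilyloxy)phenyl]prop-2-enoic acid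
Product: 4 (E)-[4-(2-bromoethenyl)phenoxy](tert-butyl)dimethylsilane
Conditions: NBS (1.05 equiv), LiOAc (10 mol %), MeCN/H2O 19:1, rt
Reagents that add atoms: N-bromosuccinimide (NBS), BrN1C(=O)CCC1=O
Why: Catalytic Hunsdiecker-type bromodecarboxylation of an electron-rich cinnamic acid (bromonium, then loss of CO2) gives the (E)-alkenyl bromide.

Step 3
Reactants: 5 4-methylphenol (p-cresol)
Product: 6 tert-butyldimethyl(4-methylphenoxy)silane
Conditions: TBSCl (1.1 equiv), imidazole (2 equiv), DMF, rt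
Reagents that add atoms: tert-butyldimethylsilyl chloride (TBSCl), CC(C)(C)[Si](C)(C)Cl
Why: Standard phenol silylation.

Step 4
Reactants: 6 tert-butyldimethyl(4-methylphenoxy)silane
Product: 7 [4-(bromomethyl)phenoxy](tert-butyl)dimethylsilane
Conditions: NBS (1.05 equiv), AIBN (5 mol %), PhCF3, 80 °C
Reagents that add atoms: N-bromosuccinimide (NBS), BrN1C(=O)CCC1=O
Why: Wohl–Ziegler radical bromination at the only benzylic position.

Step 5
Reactants: 8 7-methoxycoumarin and 4 (E)-[4-(2-bromoethenyl)phenoxy](tert-butyl)dimethylsilane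
Product: 10 (4S)-4-{(E)-2-[4-(tert-butyldimethylsilyloxy)phenyl]ethenyl}-7-methoxy-3,4-dihydro-2H-chromen-2-one, via trimethylsilyl ketene acetal 9 (not isolated)
Conditions: NiBr2(dme) (10 mol %), i-Pr-PyBox (12 mol %, the enantiomer that gives the 4S lactone), Mn powder (2.5 equiv), Me3SiCl (1.5 equiv), DMA, 0 °C → rt; then 1 M HCl/THF, 0 °C; one recrystallisation to raise ee
Reagents that add atoms: none
Why: Proposed new method: nickel homoenolate cross-coupling – zerovalent nickel and Me3SiCl turn the coumarin (a planar cyclic enoate, reduced about as easily as cyclohexenone) into a 1-silyloxy-allyl nickel species in which C4, normally the electrophilic β-carbon, carries the metal; this couples with the alkenyl bromide (the second electrophile) with retention of the E geometry while Mn regenerates the low-valent catalyst, and the C2-symmetric PyBox ligand (a chiral analogue of the terpyridine used in the racemic reaction) shields one face of the allyl fragment so that the new C4 stereocenter forms as 4S; closest known reaction type: nickel-catalysed reductive conjugate addition of aryl and alkenyl halides to enones with chlorosilanes, and enantioselective nickel-catalysed reductive cross-coupling of alkenyl bromides with benzylic electrophiles.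

Step 6
Reactants: 10 (4S)-4-alkenyl dihydrocoumarin and 7 [4-(bromomethyl)phenoxy](tert-butyl)dimethylsilane
Product: 12 (3R,4R)-3-[4-(tert-butyldimethylsilyloxy)benzyl]-4-{(E)-2-[4-(tert-butyldimethylsilyloxy)phenyl]ethenyl}-7-methoxy-3,4-dihydro-2H-chromen-2-one (3,4-trans), via lithium enolate 11 (not isolated)
Conditions: LiN(SiMe3)2 (1.05 equiv), THF, −78 °C, 30 min; 7 (1.2 equiv), −78 → −50 °C
Reagents that add atoms: none
Why: Enolate alkylation (SN2) occurs on the face opposite the C4 alkenyl group, giving the 3,4-trans lactone with C3 as R (the C4 descriptor changes from S to R only because the C3 branch gains priority).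

Step 7
Reactants: 12 (3R,4R)-trans lactone and 13 1-bromo-2,4-dimethoxybenzene
Product: 17 (2R,3R,4R)-3-[4-(tert-butyldimethylsilyloxy)benzyl]-4-{(E)-2-[4-(tert-butyldimethylsilyloxy)phenyl]ethenyl}-2-(2,4-dimethoxyphenyl)-7-methoxychroman, via 2,4-dimethoxyphenyllithium 14 (not isolated), via lithium keto-phenoxide 15 (not isolated), via benzylic alcohol 16 (not isolated)
Conditions: 13 (1.2 equiv), n-BuLi (1.15 equiv), THF, −78 °C, 30 min; add 12, −78 °C, 1 h; LiBH4 (2 equiv), −78 → 0 °C; then 2 M aq HCl to pH 1, rt, 2 h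
Reagents that add atoms: none
Why: Bromine–lithium exchange and acyl substitution on the aryl lactone give the aryl ketone, which LiBH4 reduces in the same pot before its α-stereocenter can epimerise; on acidification the 2,4-dimethoxybenzylic alcohol ionises (SN1 cycloetherification) and the ring-A phenol closes the chroman reversibly, so C2 settles as the all-equatorial 2,3-trans isomer (2R).

Step 8
Reactants: 17 bis-silyl ether of caraganin C
Product: 18 caraganin C, (2R,3R,4R)-2-(2,4-dimethoxyphenyl)-3-(4-hydroxybenzyl)-4-[(E)-2-(4-hydroxyphenyl)ethenyl]-7-methoxychroman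
Conditions: Bu4NF (2.5 equiv), AcOH (2.5 equiv), THF, 0 °C → rt
Reagents that add atoms: none
Why: Fluoride desilylation of the two aryl silyl ethers under buffered conditions touches neither the chroman stereocenters nor the alkene.

## Compound list

1 | (E)-3-(4-hydroxyphenyl)prop-2-enoic acid (p-coumaric acid) | OC(=O)/C=C/c1ccc(O)cc1 | starting material
2 | tert-butyldimethylsilyl (E)-3-[4-(tert-butyldimethylsilyloxy)phenyl]prop-2-enoate | CC(C)(C)[Si](C)(C)OC(=O)/C=C/c1ccc(O[Si](C)(C)C(C)(C)C)cc1 | intermediate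
3 | (E)-3-[4-(tert-butyldimethylsilyloxy)phenyl]prop-2-enoic acid | OC(=O)/C=C/c1ccc(O[Si](C)(C)C(C)(C)C)cc1 | intermediate
4 | (E)-[4-(2-bromoethenyl)phenoxy](tert-butyl)dimethylsilane | Br/C=C/c1ccc(O[Si](C)(C)C(C)(C)C)cc1 | intermediate
5 | 4-methylphenol (p-cresol) | Cc1ccc(O)cc1 | starting material
6 | tert-butyldimethyl(4-methylphenoxy)silane | Cc1ccc(O[Si](C)(C)C(C)(C)C)cc1 | intermediate
7 | [4-(bromomethyl)phenoxy](tert-butyl)dimethylsilane | BrCc1ccc(O[Si](C)(C)C(C)(C)C)cc1 | intermediate
8 | 7-methoxycoumarin (7-methoxy-2H-chromen-2-one) | COc1ccc2c(c1)OC(=O)C=C2 | starting material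
9 | (4R)-4-{(E)-2-[4-(tert-butyldimethylsilyloxy)phenyl]ethenyl}-7-methoxy-2-(trimethylsilyloxy)-4H-chromene (same spatial arrangement at C4 as 10) | COc1ccc2c(c1)OC(O[Si](C)(C)C)=C[C@H]2/C=C/c1ccc(O[Si](C)(C)C(C)(C)C)cc1 | intermediate
10 | (4S)-4-{(E)-2-[4-(tert-butyldimethylsilyloxy)phenyl]ethenyl}-7-methoxy-3,4-dihydro-2H-chromen-2-one | COc1ccc2c(c1)OC(=O)C[C@H]2/C=C/c1ccc(O[Si](C)(C)C(C)(C)C)cc1 | intermediate
11 | lithium enolate of 10 (lithium (4R)-4-alkenyl-7-methoxy-4H-chromen-2-olate) | COc1ccc2c(c1)OC(O[Li])=C[C@H]2/C=C/c1ccc(O[Si](C)(C)C(C)(C)C)cc1 | intermediate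
12 | (3R,4R)-3-[4-(tert-butyldimethylsilyloxy)benzyl]-4-{(E)-2-[4-(tert-butyldimethylsilyloxy)phenyl]ethenyl}-7-methoxy-3,4-dihydro-2H-chromen-2-one | COc1ccc2c(c1)OC(=O)[C@H](Cc1ccc(O[Si](C)(C)C(C)(C)C)cc1)[C@H]2/C=C/c1ccc(O[Si](C)(C)C(C)(C)C)cc1 | intermediate
13 | 1-bromo-2,4-dimethoxybenzene | COc1ccc(Br)c(OC)c1 | starting material
14 | 2,4-dimethoxyphenyllithium | [Li]c1ccc(OC)cc1OC | intermediate
15 | lithium phenoxide of (2R,3R,4E)-2-[4-(tert-butyldimethylsilyloxy)benzyl]-5-[4-(tert-butyldimethylsilyloxy)phenyl]-1-(2,4-dimethoxyphenyl)-3-(2-hydroxy-4-methoxyphenyl)pent-4-en-1-one | O=C(c1ccc(OC)cc1OC)[C@H](Cc1ccc(O[Si](C)(C)C(C)(C)C)cc1)[C@@H](/C=C/c1ccc(O[Si](C)(C)C(C)(C)C)cc1)c1ccc(OC)cc1O[Li] | intermediate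
16 | (2R,3R,4E)-2-[4-(tert-butyldimethylsilyloxy)benzyl]-5-[4-(tert-butyldimethylsilyloxy)phenyl]-1-(2,4-dimethoxyphenyl)-3-(2-hydroxy-4-methoxyphenyl)pent-4-en-1-ol (both C1 epimers) | OC(c1ccc(OC)cc1OC)[C@H](Cc1ccc(O[Si](C)(C)C(C)(C)C)cc1)[C@@H](/C=C/c1ccc(O[Si](C)(C)C(C)(C)C)cc1)c1ccc(OC)cc1O | intermediate
17 | (2R,3R,4R)-3-[4-(tert-butyldimethylsilyloxy)benzyl]-4-{(E)-2-[4-(tert-butyldimethylsilyloxy)phenyl]ethenyl}-2-(2,4-dimethoxyphenyl)-7-methoxychroman | COc1ccc2c(c1)O[C@@H](c1ccc(OC)cc1OC)[C@H](Cc1ccc(O[Si](C)(C)C(C)(C)C)cc1)[C@H]2/C=C/c1ccc(O[Si](C)(C)C(C)(C)C)cc1 | intermediate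
18 | caraganin C, (2R,3R,4R)-2-(2,4-dimethoxyphenyl)-3-(4-hydroxybenzyl)-4-[(E)-2-(4-hydroxyphenyl)ethenyl]-7-methoxychroman | COc1ccc2c(c1)O[C@@H](c1ccc(OC)cc1OC)[C@H](Cc1ccc(O)cc1)[C@H]2/C=C/c1ccc(O)cc1 | target

## Step count and risk

Total step count: 8. Longest linear sequence: 6 (steps 1, 2, 5, 6, 7, 8).

Steps most likely to fail:

Step 5 (nickel homoenolate alkenylation). The reaction is unproven on an enoate and the level of enantioselectivity is unknown. Fallback: starting from 8, conjugate borylation with B2pin2 and MeOH in THF, catalysed by CuCl/NaOt-Bu/(R)-Segphos, gives the boron homoenolate (4R)-7-methoxy-4-(4,4,5,5-tetramethyl-1,3,2-dioxaborolan-2-yl)-3,4-dihydro-2H-chromen-2-one F1. Its secondary benzylic C–B bond is then cross-coupled with 4 under Pd(PPh3)4/Ag2O in DME with retention, which returns to the route at 10. The ligand enantiomer is chosen to match the stereochemical course found for the coupling.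

Step 6 (benzylation of an aryl-lactone enolate). Ring opening to a ketene, O-alkylation or double alkylation may compete. Fallback: starting from 10, the lithium enolate is added at −78 °C to commercial 4-(tert-butyldimethylsilyloxy)benzaldehyde, again anti to the C4 substituent. This aldol addition gives the β-hydroxy lactone (3S,4R)-3-{hydroxy[4-(tert-butyldimethylsilyloxy)phenyl]methyl}-4-{(E)-2-[4-(tert-butyldimethylsilyloxy)phenyl]ethenyl}-7-methoxy-3,4-dihydro-2H-chromen-2-one F2 as carbinol epimers. The benzylic hydroxyl is then removed by ionic hydrogenation (Et3SiH, BF3·OEt2, CH2Cl2, −78 °C), which returns to the route at 12.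

Step 7 (aryllithium opening, in-pot reduction and cyclisation). Enolisation of the α-branched lactone, double aryl addition or epimerisation of ketone 15 are the dangers. Fallback: starting from 12, the lactone is reduced with i-Bu2AlH (CH2Cl2, −78 °C) to the lactol (3R,4R)-3-[4-(tert-butyldimethylsilyloxy)benzyl]-4-{(E)-2-[4-(tert-butyldimethylsilyloxy)phenyl]ethenyl}-7-methoxy-3,4-dihydro-2H-chromen-2-ol F3. Its open hydroxy-aldehyde form is treated with 2,4-(MeO)2C6H3MgBr (from 13 and Mg, 3 equiv, THF, 0 °C), so that no epimerisable ketone is ever formed. This returns to the route at 16, which is cyclised with the acid treatment of step 7.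

Further compounds

F1 | step 5 | (4R)-7-methoxy-4-(4,4,5,5-tetramethyl-1,3,2-dioxaborolan-2-yl)-3,4-dihydro-2H-chromen-2-one | COc1ccc2c(c1)OC(=O)C[C@H]2B1OC(C)(C)C(C)(C)O1
F2 | step 6 | (3S,4R)-3-{hydroxy[4-(tert-butyldimethylsilyloxy)phenyl]methyl}-4-{(E)-2-[4-(tert-butyldimethylsilyloxy)phenyl]ethenyl}-7-methoxy-3,4-dihydro-2H-chromen-2-one (carbinol epimers) | COc1ccc2c(c1)OC(=O)[C@H](C(O)c1ccc(O[Si](C)(C)C(C)(C)C)cc1)[C@H]2/C=C/c1ccc(O[Si](C)(C)C(C)(C)C)cc1
F3 | step 7 | (3R,4R)-3-[4-(tert-butyldimethylsilyloxy)benzyl]-4-{(E)-2-[4-(tert-butyldimethylsilyloxy)phenyl]ethenyl}-7-methoxy-3,4-dihydro-2H-chromen-2-ol (anomer mixture) | COc1ccc2c(c1)OC(O)[C@H](Cc1ccc(O[Si](C)(C)C(C)(C)C)cc1)[C@H]2/C=C/c1ccc(O[Si](C)(C)C(C)(C)C)cc1
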